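In millimolar the catalyst is small: 12 mM of it against 400 mM of starting material in ash, so its balance is the one we write.

in all of them: free catalyst 12 mM; time 40 s
- ash: starting material 0.40 M
- maple: starting material 0.80 M
- alder: starting material 1.5 M
- elm: starting material 3.0 M

    catalyst intermediate B ⇌ free catalyst + target (K1 = 0.472 M, k1 = 1.76 s⁻¹)
    starting material + target ⇌ idle adduct, settled at all times (K2 = 1.1 M⁻¹)
    catalyst intermediate A → catalyst intermediate B (k3 = 20.4 s⁻¹)
    starting material + free catalyst ⇌ catalyst intermediate A (K4 = 1.4 M⁻¹, k4 = 2.48 M⁻¹ s⁻¹)

- a species is counted by the starting material in it: one idle adduct counts as two
- amounts and yields of target count idle adduct too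
- in an amount of target, one idle adduct counts as one target
- the concentration of target that is asked is that of its free form alone
- "hardly changes" means that all values lie within two and a half points (for a concentration: within two and a half percent of the largest)
- run time (ash): 40 s

- [target] (only what is free in solution) at the end for ash, maple, alder, elm, in this order
- how the row runs (falls all the way / hardly changes / rises all the way / rises, then falls / falls, then rises)

1. Free catalyst and catalyst intermediates A and B add up to the charge. If A and B pass catalyst on as fast as they receive it, each stands in proportion to free catalyst. The free share is then f = 1/L, with load L = 1 + g·S + P/0.472 M. S is starting material and P is free target, both in molar. The grip g, the load added per molar of starting material, is 1.41 M⁻¹.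

2. Let T be the target made, counting idle adduct and target held in B. It grows at κ·S·f times the catalyst charge, with κ = 2.28 M⁻¹ s⁻¹.

3. From above, for ash: with f at its limit of 1 and S no higher than the charge minus T, T stays below 0.266 M. Holding f at its start value of 0.640 tightens this to 0.201 M, though that step is our judgement, not a proof. Adduct balance then puts our estimated ceiling for free target at 0.171 M.

4. From below, for ash: we take the worst load, f = 0.502, and the worst capture of S by target. On the same judgement, this gives T above 0.145 M. Taking off the whole catalyst charge and the adduct leaves free target above 0.104 M.

5. The forecast gives 0.155 M, 0.208 M, 0.221 M and 0.177 M, and its shape for the row is: rises, then falls. Its ash value lies inside our bracket. Its ground: “More starting material makes more product, but at high S it is increasingly trapped as adduct, so free target rises, then falls.”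

6. The simulation gives 0.156 M, 0.211 M, 0.225 M and 0.180 M, so the row rises, then falls. Ash also lies inside the bracket.

With the end readings, the load gives ash a free share of 63.2%, and 63.2% stands there. For elm it gives 23.7%, and 23.7% stands there, while catalyst intermediate B, elm's resting state at that moment, holds 71.0% of the catalyst charged. Elm's low end value comes in part from the binding of starting material and target into idle adduct, acting together with the hour of the reading. With that binding struck out, elm ends at 0.546 M and the row rises all the way. Read at 400 s instead, elm's free target stands at 1.72 M.

(The rate constants were drawn at random within sensible limits; the flask was simulated.)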